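**Retrosynthetic overview**
- Feature: in ring B only C4 is an unsubstituted CH2, and it lies between ring A carbon C4a and C3. Removing C4 contracts ring B to a trans-3-aryl-2-(oxymethyl)indan-1-one whose carbonyl carbon is C3.
- Key disconnection: C4–C4a and C3–C4. Both form when the carbon of Me3SiCHN2 is inserted into the aryl–carbonyl bond of that indanone, so ring B arises by enlargement and not by closure.
- Five-membered ring: closed by enantioselective Rh-catalysed hydroacylation of a 2-(1-arylvinyl)benzaldehyde, which sets C1. C2 is then set trans by enolate hydroxymethylation.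
- Ring A: symmetric 5-bromo-1,2,3-trimethoxybenzene is formylated, and the new CHO steers BCl3 to its two neighbouring OMe groups. Bromination of a 2,3-dialkoxy-4-methoxybenzaldehyde is avoided because it would go next to the 4-OMe group, para to the 2-oxygen.
- Endgame: C3 ketone → C3=C4 enol triflate → ester → CH2OH, with C3 set by hydrogenation directed by the C2 CH2OH. The C8 oxygen peri to the C1 aryl group makes equilibration of a C3 aldehyde to the all-trans isomer unsafe. Ring order: rings A and C are bought, then the five-membered ring, then ring B.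

Key step: step 12

Numbering: tetralin and dihydronaphthalene compounds use the lignan numbering of the target. C1 bears ring C, C2 and C3 bear the CH2O groups, C4 is the CH2, and ring A is C4a–C8a with OMe at C6 and oxygens at C7 and C8. Indanones keep their own numbering.

Assumption: the sense of induction of (S)-BINAP in step 9 is taken by analogy with simpler α-substituted 2-vinylbenzaldehydes. If a pilot run gives the (3R)-indanone, (R)-BINAP is used and nothing else changes.

**Step 1**
Reactants: 1 5-bromo-1,2,3-trimethoxybenzene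
Product: 2 6-bromo-2,3,4-trimethoxybenzaldehyde
Conditions: Cl2CHOMe, TiCl4, CH2Cl2, 0 °C; then H2O
Reagents that add atoms: dichloromethyl methyl ether, COC(Cl)Cl; water, O
Why: Rieche formylation, in which the two open positions of 1 are equivalent by symmetry and each is para to an outer methoxy group, so only one aldehyde can form.

**Step 2**
Reactants: 2 6-bromo-2,3,4-trimethoxybenzaldehyde
Product: 3 6-bromo-2,3-dihydroxy-4-methoxybenzaldehyde
Conditions: BCl3 (2.2 equiv), CH2Cl2, 0 °C → rt; then H2O
Reagents that add atoms: none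
Why: Chelation-controlled aryl methyl ether cleavage, in which BCl3 held by the aldehyde oxygen cleaves the ortho methoxy group, the aryloxyboron chloride reaches the next methoxy group to close a catechol borate, and the remote 4-methoxy group is left, as is known for 2,3,4-trimethoxybenzaldehyde.

**Step 3**
Reactants: 3 6-bromo-2,3-dihydroxy-4-methoxybenzaldehyde
Product: 4 2,3-bis(benzyloxy)-6-bromo-4-methoxybenzaldehyde
Conditions: BnBr (2.5 equiv), K2CO3, DMF, 60 °C
Reagents that add atoms: benzyl bromide, BrCc1ccccc1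
Why: Williamson ether synthesis, warmed because the 2-hydroxyl group is hydrogen-bonded to the aldehyde.

**Step 4**
Reactants: 5 4-bromo-2-methoxyphenol
Product: 6 1-(benzyloxy)-4-bromo-2-methoxybenzene
Conditions: BnBr, K2CO3, acetone, reflux
Reagents that add atoms: benzyl bromide, BrCc1ccccc1
Why: Williamson ether synthesis on an unhindered phenol.

**Step 5**
Reactants: 6 1-(benzyloxy)-4-bromo-2-methoxybenzene; 4 2,3-bis(benzyloxy)-6-bromo-4-methoxybenzaldehyde
Product: 8 [2,3-bis(benzyloxy)-6-bromo-4-methoxyphenyl][4-(benzyloxy)-3-methoxyphenyl]methanol (racemic), via arylmagnesium bromide 7 (not isolated)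
Conditions: Mg turnings, I2 (cat.), THF, reflux; then 4, THF, 0 °C → rt; sat. aq NH4Cl
Reagents that add atoms: magnesium, [Mg] (stays only in intermediate 7, none of it in 8)
Why: Grignard addition, in which the arylmagnesium bromide adds to the aldehyde much faster than it exchanges with the aryl bromide of 4, and the racemic carbinol centre is erased in step 6.

**Step 6**
Reactants: 8 the diarylmethanol
Product: 9 [2,3-bis(benzyloxy)-6-bromo-4-methoxyphenyl][4-(benzyloxy)-3-methoxyphenyl]methanone
Conditions: Dess–Martin periodinane, CH2Cl2, rt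
Reagents that add atoms: none
Why: Dess–Martin oxidation of a benzhydrol under near-neutral conditions, which avoids ionisation of the electron-rich diarylmethanol.

**Step 7**
Reactants: 9 the diaryl ketone
Product: 10 3,4-bis(benzyloxy)-2-{1-[4-(benzyloxy)-3-methoxyphenyl]ethenyl}-1-bromo-5-methoxybenzene
Conditions: Ph3PCH3Br (3 equiv), KOt-Bu (3 equiv), toluene, 90 °C
Reagents that add atoms: methyltriphenylphosphonium bromide, C[P+](c1ccccc1)(c1ccccc1)c1ccccc1.[Br-]
Why: Wittig methylenation of a ketone that cannot enolise, so the crowded carbonyl group can be forced with excess ylide under the hot KOt-Bu protocol used for hindered ketones, which aryl bromide and benzyl ethers tolerate.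

**Step 8**
Reactants: 10 the bromo diarylethene
Product: 12 3,4-bis(benzyloxy)-2-{1-[4-(benzyloxy)-3-methoxyphenyl]ethenyl}-5-methoxybenzaldehyde, via aryllithium 11 (not isolated)
Conditions: n-BuLi (1.05 equiv), THF, −78 °C; DMF, −78 → 0 °C; H2O
Reagents that add atoms: N,N-dimethylformamide, CN(C)C=O; n-butyllithium, [Li]CCCC (lithium stays only in intermediate 11)
Why: Bromine–lithium exchange followed by Bouveault-type formylation, in which exchange at −78 °C outruns both addition of n-BuLi to the twisted, electron-rich diarylethene and benzylic deprotonation.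

**Step 9**
Reactants: 12 the 2-(1-arylvinyl)benzaldehyde
Product: 13 (3S)-4,5-bis(benzyloxy)-3-[4-(benzyloxy)-3-methoxyphenyl]-6-methoxyindan-1-one
Conditions: [Rh(nbd)2]BF4 (5 mol %), (S)-BINAP (5.5 mol %), H2 then Ar purge (activation), CH2Cl2, 25–40 °C
Reagents that add atoms: none
Why: Intramolecular alkene hydroacylation, in which the cationic monovalent rhodium complex inserts into the aldehyde C–H bond, hydride adds to the inner alkene carbon on the face chosen by the axially chiral bisphosphine (setting indanone C3, the later C1, as S), and reductive elimination from the six-membered acyl rhodacycle closes the five-membered ring, as established for α-substituted 2-vinylbenzaldehydes.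

**Step 10**
Reactants: 13 the (3S)-indanone
Product: 15 (2S,3S)-4,5-bis(benzyloxy)-3-[4-(benzyloxy)-3-methoxyphenyl]-2-(hydroxymethyl)-6-methoxyindan-1-one, via lithium enolate 14 (not isolated)
Conditions: LiN(SiMe3)2, THF, −78 °C; CH2O (gas, from cracked paraformaldehyde), −78 °C; sat. aq NH4Cl at −78 °C
Reagents that add atoms: formaldehyde, C=O; lithium hexamethyldisilazide, [Li]N([Si](C)(C)C)[Si](C)(C)C (lithium stays only in intermediate 14)
Why: Aldol addition of a lithium enolate to formaldehyde, in which the flat enolate is attacked on the face opposite the C3 aryl group to give the 2,3-trans ketol, which is also the more stable epimer at this enolisable centre.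

**Step 11**
Reactants: 15 the trans ketol
Product: 16 (2S,3S)-4,5-bis(benzyloxy)-3-[4-(benzyloxy)-3-methoxyphenyl]-2-{[(tert-butyldiphenylsilyl)oxy]methyl}-6-methoxyindan-1-one
Conditions: t-BuPh2SiCl, imidazole, CH2Cl2, 0 °C → rt
Reagents that add atoms: tert-butyl(chloro)diphenylsilane, CC(C)(C)[Si](Cl)(c1ccccc1)c1ccccc1
Why: Imidazole-promoted silylation of the primary alcohol, mild enough to avoid retro-aldol cleavage or dehydration, giving an ether that withstands BF3·OEt2 in the cold and can later be removed beside benzyl ethers and an alkene, which a benzyl ether on this oxygen could not.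

**Step 12**
Reactants: 16 the silyl-protected trans-indanone; 17 trimethylsilyldiazomethane
Product: 19 (1S,2S)-7,8-bis(benzyloxy)-1-[4-(benzyloxy)-3-methoxyphenyl]-2-{[(tert-butyldiphenylsilyl)oxy]methyl}-6-methoxy-3-oxotetralin, via 4-trimethylsilyl ketone 18 (not isolated)
Conditions: 17 (2 M in hexanes, 2 equiv), BF3·OEt2 (1.5 equiv), CH2Cl2, −78 → −20 °C; then 1 M aq HCl, THF, 0 °C
Reagents that add atoms: trimethylsilyldiazomethane (17), C[Si](C)(C)C=[N+]=[N-]
Why: BF3 binds the indanone oxygen, the nucleophilic diazo carbon of 17 adds to the carbonyl carbon (the later C3), and the β-oxido diazonium ion loses N2 while ring A carbon C4a shifts from C3 to the diazo carbon, so C4–C4a and C3–C4 are both in place in α-silyl ketone 18, which dilute acid protodesilylates to 19. This is the Lewis-acid-promoted diazoalkane homologation of ketones (Tiffeneau–Demjanov type), known with Me3SiCHN2/BF3·OEt2 to turn benzo-fused 1-cycloalkanones into their ring-enlarged 2-oxo homologues. Ring B is therefore made by one-carbon enlargement of the five-membered ring through a 1,2-aryl shift and not by a cyclisation. No lasting stereocentre is created: the silyl-bearing C4 becomes CH2, C1 is untouched, and C2, α to the carbonyl before and after, stays in its favoured trans arrangement. The step needs migration of C4a instead of C2, and a single insertion. The aryl carbon migrates through a phenonium-like transition state stabilised by the C7 benzyloxy oxygen para to C4a, C2 is a hindered secondary carbon made electron-poor by its β-silyloxy group, and the bulky Me3Si group on C4 (or the silyl enol ether it can rearrange to) keeps the more electrophilic product ketone from reacting again.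

**Step 13**
Reactants: 19 the 3-oxotetralin
Product: 21 (1S,2S)-7,8-bis(benzyloxy)-1-[4-(benzyloxy)-3-methoxyphenyl]-2-{[(tert-butyldiphenylsilyl)oxy]methyl}-6-methoxy-1,2-dihydronaphthalen-3-yl trifluoromethanesulfonate, via potassium enolate 20 (not isolated)
Conditions: KN(SiMe3)2, THF, −78 °C; PhNTf2, −78 → 0 °C; H2O
Reagents that add atoms: N-phenylbis(trifluoromethanesulfonimide), O=S(=O)(N(c1ccccc1)S(=O)(=O)C(F)(F)F)C(F)(F)F; potassium hexamethyldisilazide, [K]N([Si](C)(C)C)[Si](C)(C)C (potassium stays only in intermediate 20)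
Why: Enol triflate formation, in which the benzylic C4 hydrogens are both more acidic and less hindered, so the ring-A-conjugated C3=C4 enolate forms and C2, whose deprotonation would expel silyloxide, is left alone.

**Step 14**
Reactants: 21 the enol triflate
Product: 22 methyl (1S,2R)-7,8-bis(benzyloxy)-1-[4-(benzyloxy)-3-methoxyphenyl]-2-{[(tert-butyldiphenylsilyl)oxy]methyl}-6-methoxy-1,2-dihydronaphthalene-3-carboxylate
Conditions: Pd(OAc)2 (5 mol %), dppp (5 mol %), CO (1 atm), MeOH, Et3N, DMF, 60 °C
Reagents that add atoms: carbon monoxide, [C-]#[O+]; methanol, CO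
Why: Palladium-catalysed methoxycarbonylation of an enol triflate, in which oxidative addition to zerovalent palladium, CO insertion and methanolysis of the acylpalladium species replace OTf by CO2Me and bring in the last carbon without a base strong enough to touch C1 or C2.

**Step 15**
Reactants: 22 the unsaturated ester
Product: 23 {(1S,2R)-7,8-bis(benzyloxy)-1-[4-(benzyloxy)-3-methoxyphenyl]-2-{[(tert-butyldiphenylsilyl)oxy]methyl}-6-methoxy-1,2-dihydronaphthalen-3-yl}methanol
Conditions: i-Bu2AlH (2.5 equiv), CH2Cl2, −78 → 0 °C; aq potassium sodium tartrate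
Reagents that add atoms: none
Why: 1,2-Reduction of a conjugated ester with i-Bu2AlH, which stops at the allylic alcohol and leaves silyl and benzyl ethers alone.

**Step 16**
Reactants: 23 the silyl-protected allylic alcohol
Product: 24 {(1S,2R)-7,8-bis(benzyloxy)-1-[4-(benzyloxy)-3-methoxyphenyl]-6-methoxy-1,2-dihydronaphthalene-2,3-diyl}dimethanol
Conditions: n-Bu4NF, THF, 0 °C → rt; H2O
Reagents that add atoms: none
Why: Fluoride-induced desilylation driven by the Si–F bond, to which benzyl ethers and the alkene are inert.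

**Step 17**
Reactants: 24 the unsaturated diol
Product: 25 {(1S,2R,3R)-7,8-bis(benzyloxy)-1-[4-(benzyloxy)-3-methoxyphenyl]-6-methoxy-1,2,3,4-tetrahydronaphthalene-2,3-diyl}dimethanol
Conditions: [Ir(cod)(PCy3)(py)]PF6 (5–10 mol %), H2 (1–10 bar), CH2Cl2, rt
Reagents that add atoms: none
Why: Hydroxyl-directed homogeneous hydrogenation, in which the C1 aryl group is pseudoaxial (pushed there by the peri C8 benzyloxy group) and shields one face, while the trans C2 CH2OH is pseudoaxial on the other face, binds the cationic iridium together with the alkene and delivers both hydrogens from its own side, so the C3 CH2OH ends trans to it (3R), as is known for cyclic homoallylic alcohols, and benzyl ethers survive.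

**Step 18**
Reactants: 25 the tri-O-benzyl ether
Product: 26 (6R,7R,8S)-8-(4-hydroxy-3-methoxyphenyl)-6,7-bis(hydroxymethyl)-3-methoxy-5,6,7,8-tetrahydronaphthalene-1,2-diol (lignan numbering 1S,2R,3R; CNP0219328.1)
Conditions: H2 (1 atm), Pd/C (10 wt % Pd), MeOH–EtOAc, rt; work-up under Ar
Reagents that add atoms: none
Why: Hydrogenolysis of the three aryl benzyl ethers over palladium, which touches no stereocentre.

**Compound list**
1 | 5-bromo-1,2,3-trimethoxybenzene | COc1cc(Br)cc(OC)c1OC | starting material
2 | 6-bromo-2,3,4-trimethoxybenzaldehyde | COc1cc(Br)c(C=O)c(OC)c1OC | intermediate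
3 | 6-bromo-2,3-dihydroxy-4-methoxybenzaldehyde | COc1cc(Br)c(C=O)c(O)c1O | intermediate
4 | 2,3-bis(benzyloxy)-6-bromo-4-methoxybenzaldehyde | COc1cc(Br)c(C=O)c(OCc2ccccc2)c1OCc1ccccc1 | intermediate
5 | 4-bromo-2-methoxyphenol | COc1cc(Br)ccc1O | starting material
6 | 1-(benzyloxy)-4-bromo-2-methoxybenzene | COc1cc(Br)ccc1OCc1ccccc1 | intermediate
7 | [4-(benzyloxy)-3-methoxyphenyl]magnesium bromide | COc1cc([Mg]Br)ccc1OCc1ccccc1 | intermediate
8 | [2,3-bis(benzyloxy)-6-bromo-4-methoxyphenyl][4-(benzyloxy)-3-methoxyphenyl]methanol (racemic) | COc1cc(C(O)c2c(Br)cc(OC)c(OCc3ccccc3)c2OCc2ccccc2)ccc1OCc1ccccc1 | intermediate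
9 | [2,3-bis(benzyloxy)-6-bromo-4-methoxyphenyl][4-(benzyloxy)-3-methoxyphenyl]methanone | COc1cc(C(=O)c2c(Br)cc(OC)c(OCc3ccccc3)c2OCc2ccccc2)ccc1OCc1ccccc1 | intermediate
10 | 3,4-bis(benzyloxy)-2-{1-[4-(benzyloxy)-3-methoxyphenyl]ethenyl}-1-bromo-5-methoxybenzene | COc1cc(C(=C)c2c(Br)cc(OC)c(OCc3ccccc3)c2OCc2ccccc2)ccc1OCc1ccccc1 | intermediate
11 | {3,4-bis(benzyloxy)-2-{1-[4-(benzyloxy)-3-methoxyphenyl]ethenyl}-5-methoxyphenyl}lithium | COc1cc(C(=C)c2c([Li])cc(OC)c(OCc3ccccc3)c2OCc2ccccc2)ccc1OCc1ccccc1 | intermediate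
12 | 3,4-bis(benzyloxy)-2-{1-[4-(benzyloxy)-3-methoxyphenyl]ethenyl}-5-methoxybenzaldehyde | COc1cc(C(=C)c2c(C=O)cc(OC)c(OCc3ccccc3)c2OCc2ccccc2)ccc1OCc1ccccc1 | intermediate
13 | (3S)-4,5-bis(benzyloxy)-3-[4-(benzyloxy)-3-methoxyphenyl]-6-methoxyindan-1-one | COc1cc([C@H]2c3c(cc(OC)c(OCc4ccccc4)c3OCc3ccccc3)C(=O)C2)ccc1OCc1ccccc1 | intermediate
14 | lithium C1=C2 enolate of 13 (C3 still S) | COc1cc([C@H]2c3c(cc(OC)c(OCc4ccccc4)c3OCc3ccccc3)C(O[Li])=C2)ccc1OCc1ccccc1 | intermediate
15 | (2S,3S)-4,5-bis(benzyloxy)-3-[4-(benzyloxy)-3-methoxyphenyl]-2-(hydroxymethyl)-6-methoxyindan-1-one | COc1cc([C@H]2c3c(cc(OC)c(OCc4ccccc4)c3OCc3ccccc3)C(=O)[C@@H]2CO)ccc1OCc1ccccc1 | intermediate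
16 | (2S,3S)-4,5-bis(benzyloxy)-3-[4-(benzyloxy)-3-methoxyphenyl]-2-{[(tert-butyldiphenylsilyl)oxy]methyl}-6-methoxyindan-1-one | COc1cc([C@H]2c3c(cc(OC)c(OCc4ccccc4)c3OCc3ccccc3)C(=O)[C@@H]2CO[Si](c2ccccc2)(c2ccccc2)C(C)(C)C)ccc1OCc1ccccc1 | intermediate
17 | trimethylsilyldiazomethane | C[Si](C)(C)C=[N+]=[N-] | starting material
18 | (1S,2S)-3-oxotetralin 19 carrying Me3Si at C4 (C4 epimers) | COc1cc([C@H]2c3c(cc(OC)c(OCc4ccccc4)c3OCc3ccccc3)C([Si](C)(C)C)C(=O)[C@@H]2CO[Si](c2ccccc2)(c2ccccc2)C(C)(C)C)ccc1OCc1ccccc1 | intermediate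
19 | (1S,2S)-7,8-bis(benzyloxy)-1-[4-(benzyloxy)-3-methoxyphenyl]-2-{[(tert-butyldiphenylsilyl)oxy]methyl}-6-methoxy-3-oxotetralin [(3S,4S)-3,4-dihydronaphthalen-2(1H)-one numbering] | COc1cc([C@H]2c3c(cc(OC)c(OCc4ccccc4)c3OCc3ccccc3)CC(=O)[C@@H]2CO[Si](c2ccccc2)(c2ccccc2)C(C)(C)C)ccc1OCc1ccccc1 | intermediate
20 | potassium C3=C4 enolate of 19 | COc1cc([C@H]2c3c(cc(OC)c(OCc4ccccc4)c3OCc3ccccc3)C=C(O[K])[C@@H]2CO[Si](c2ccccc2)(c2ccccc2)C(C)(C)C)ccc1OCc1ccccc1 | intermediate
21 | (1S,2S)-1,2-dihydronaphthalen-3-yl triflate of 19 | COc1cc([C@H]2c3c(cc(OC)c(OCc4ccccc4)c3OCc3ccccc3)C=C(OS(=O)(=O)C(F)(F)F)[C@@H]2CO[Si](c2ccccc2)(c2ccccc2)C(C)(C)C)ccc1OCc1ccccc1 | intermediate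
22 | methyl (1S,2R)-1-aryl-2-(silyloxymethyl)-1,2-dihydronaphthalene-3-carboxylate | COc1cc([C@H]2c3c(cc(OC)c(OCc4ccccc4)c3OCc3ccccc3)C=C(C(=O)OC)[C@@H]2CO[Si](c2ccccc2)(c2ccccc2)C(C)(C)C)ccc1OCc1ccccc1 | intermediate
23 | (1S,2R)-3-(hydroxymethyl)-2-(silyloxymethyl)-1,2-dihydronaphthalene | COc1cc([C@H]2c3c(cc(OC)c(OCc4ccccc4)c3OCc3ccccc3)C=C(CO)[C@@H]2CO[Si](c2ccccc2)(c2ccccc2)C(C)(C)C)ccc1OCc1ccccc1 | intermediate
24 | (1S,2R)-2,3-bis(hydroxymethyl)-1,2-dihydronaphthalene, phenols as benzyl ethers | COc1cc([C@H]2c3c(cc(OC)c(OCc4ccccc4)c3OCc3ccccc3)C=C(CO)[C@@H]2CO)ccc1OCc1ccccc1 | intermediate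
25 | (1S,2R,3R)-tri-O-benzyl ether of the target | COc1cc([C@H]2c3c(cc(OC)c(OCc4ccccc4)c3OCc3ccccc3)C[C@@H](CO)[C@@H]2CO)ccc1OCc1ccccc1 | intermediate
26 | (6R,7R,8S)-8-(4-hydroxy-3-methoxyphenyl)-6,7-bis(hydroxymethyl)-3-methoxy-5,6,7,8-tetrahydronaphthalene-1,2-diol | COc1cc([C@H]2c3c(cc(OC)c(O)c3O)C[C@@H](CO)[C@@H]2CO)ccc1O | target

**Step count**
Total step count: 18. Longest linear sequence: 17 (steps 1–3 and 5–18, from 1 to 26).

**Steps most likely to fail**

**Step 12 (key step).**
- Risk: the diazo carbon may add slowly to a carbonyl group that is conjugated with the electron-rich ring A and flanked by the C2 branch. Lewis-acid-induced decay of 17, a competing shift of C2, or collapse of the adduct to an oxirane could then gain ground.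
- Fallback: the same insertion of C4 by the same aryl shift, but triggered by oxidation of an alkene instead of loss of N2.
- It sets out from 16. Petasis methylenation (Cp2TiMe2, toluene, 70 °C) is non-basic, so C2 and the β-silyloxy group are safe, and should give the (2R,3S)-1-methylideneindane F1.
- PhI(OH)OTs in 95 % MeOH then adds trivalent iodine to the exocyclic CH2 and methanol to the benzylic carbon. Ring A carbon C4a shifts to the CH2 as iodobenzene leaves, and hydrolysis of the methoxycarbenium ion comes back to the route at 19.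
- This methylenation/oxidative rearrangement pair is known chemistry for taking 1-indanones and 1-tetralones to their 2-oxo homologues.

**Step 9.**
- Risk: facial selectivity in the hydride insertion may be poor, since both substituents on the inner alkene carbon are aryl rings and the alkene is crowded by the neighbouring benzyloxy group. Decarbonylation of the acylrhodium hydride would slow turnover.
- Fallback: the stereocentre is set by reagent-controlled ketone reduction and chirality transfer.
- It sets out from 13 of insufficient enantiomeric purity, or from racemic 13 closed with the more active achiral complex [Rh(nbd)(dppe)]BF4.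
- Enolate 14 is dehydrogenated in one pot with N-tert-butylbenzenesulfinimidoyl chloride (Mukaiyama dehydrogenation) to the 3-arylinden-1-one F2.
- Corey–Bakshi–Shibata reduction (the 2-methyl-oxazaborolidine antipode that gives the 1S alcohol, BH3·SMe2) gives the (1S)-3-arylinden-1-ol F3.
- DABCO in warm THF moves the C1 hydrogen suprafacially to C3 through a tight ion pair, and tautomerisation of the enol comes back to the route at (3S)-13. This sequence is known for 3-arylindenones.

**Step 17.**
- Risk: facial selectivity may erode if binding through the in-plane allylic C3 CH2OH competes with the C2 CH2OH. The iridium hydride may also isomerise the allylic alcohol to the aldehyde.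
- Fallback: catalyst control replaces substrate direction.
- It sets out from 23, whose C2 oxygen is still silylated. Asymmetric hydrogenation uses a chiral P,N-ligated iridium complex such as [Ir(cod)(t-Bu-PHOX)]B[3,5-(CF3)2C6H3]4 (H2, 50 bar, CH2Cl2), with the ligand antipode chosen for hydrogen delivery anti to the C1 aryl group.
- This catalyst class is established for 2-substituted 3-arylallyl alcohols and should give the (1S,2R,3R)-3-(hydroxymethyl)-2-(silyloxymethyl)tetralin F4.
- n-Bu4NF in THF then removes the silyl group and comes back to the route at 25.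

**Further compounds**
F1 | step 12 | (2R,3S)-4,5-bis(benzyloxy)-3-[4-(benzyloxy)-3-methoxyphenyl]-2-{[(tert-butyldiphenylsilyl)oxy]methyl}-6-methoxy-1-methylideneindane | COc1cc([C@H]2c3c(cc(OC)c(OCc4ccccc4)c3OCc3ccccc3)C(=C)[C@@H]2CO[Si](c2ccccc2)(c2ccccc2)C(C)(C)C)ccc1OCc1ccccc1
F2 | step 9 | 4,5-bis(benzyloxy)-3-[4-(benzyloxy)-3-methoxyphenyl]-6-methoxy-1H-inden-1-one | COc1cc(C2=CC(=O)c3cc(OC)c(OCc4ccccc4)c(OCc4ccccc4)c32)ccc1OCc1ccccc1
F3 | step 9 | (1S)-4,5-bis(benzyloxy)-3-[4-(benzyloxy)-3-methoxyphenyl]-6-methoxy-1H-inden-1-ol | COc1cc(C2=C[C@H](O)c3cc(OC)c(OCc4ccccc4)c(OCc4ccccc4)c32)ccc1OCc1ccccc1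
F4 | step 17 | {(1S,2R,3R)-7,8-bis(benzyloxy)-1-[4-(benzyloxy)-3-methoxyphenyl]-2-{[(tert-butyldiphenylsilyl)oxy]methyl}-6-methoxy-1,2,3,4-tetrahydronaphthalen-3-yl}methanol | COc1cc([C@H]2c3c(cc(OC)c(OCc4ccccc4)c3OCc3ccccc3)C[C@@H](CO)[C@@H]2CO[Si](c2ccccc2)(c2ccccc2)C(C)(C)C)ccc1OCc1ccccc1
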